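**Retrosynthetic overview**

1. The last bonds are two aryl O–benzyl cleavages (hydrogenolysis). Before that, the ester C–O bond is made by SN2 union of a side-chain (R)-mesylate with unprotected caesium (R)-mevalonate, with inversion to S.
2. The δ-lactone is the only ring made; the arene comes from bromohydroquinone. It is closed by a one-flask anionic [3+3] annulation that joins benzylic C4 to carbinol C3 and the lactone carbonyl C1 to aryl C8a.
3. Enabling feature: the O2–C1(=O) unit of the lactone lies between C3–H and aryl carbon C8a. Written as an N,N-diisopropylcarbamate on O2, it first directs sparteine-controlled lithiation of C3 (sets 3R), then acts as acyl donor to a C8a aryllithium released from an aryl bromide that sits next to the CH2Br (C4) electrophile.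
4. Fragments: 2-bromo-3,6-bis(benzyloxy)benzyl bromide (3 steps from bromohydroquinone), the carbamate of (R)-5-silyloxyhexan-1-ol (4 steps from (R)-propylene oxide), and (R)-mevalonolactone.

Key step: step 8

Assumption: (−)-sparteine, (R)-propylene oxide and (R)-mevalonolactone are treated as commercial; the SMILES is read as 3R at the lactone carbon, S at the side-chain carbinol and R in the mevalonate unit.

**Route**

Step 1
Reactants: 1 2-bromobenzene-1,4-diol
Product: 2 1,4-bis(benzyloxy)-2-bromobenzene
Conditions: BnBr (2.3 equiv), K2CO3, DMF, 60 °C, N2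
Reagents that add atoms: benzyl bromide, BrCc1ccccc1
Why: Williamson ether synthesis; both phenoxides are alkylated by the benzylic bromide and the aryl bromide is inert to carbonate.

Step 2
Reactants: 2 1,4-bis(benzyloxy)-2-bromobenzene
Product: 4 [3,6-bis(benzyloxy)-2-bromophenyl]methanol, via aldehyde 3 (not isolated)
Conditions: LDA (1.2 equiv), THF, −78 °C; DMF, −78 → −20 °C; then MeOH, NaBH4, 0 °C
Reagents that add atoms: N,N-dimethylformamide, CN(C)C=O
Why: Directed ortho-lithiation removes the most acidic ring proton (between Br and OBn) at a temperature where the 2-bromoaryllithium should not lose LiBr; formylation with DMF and borohydride reduction in the same flask follow.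

Step 3
Reactants: 4 [3,6-bis(benzyloxy)-2-bromophenyl]methanol
Product: 5 1,4-bis(benzyloxy)-2-bromo-3-(bromomethyl)benzene
Conditions: PBr3 (0.4 equiv), CH2Cl2, 0 °C
Reagents that add atoms: phosphorus tribromide, BrP(Br)Br
Why: Conversion of a benzylic alcohol into its bromide through the phosphite (SN2), tolerated by aryl benzyl ethers and the aryl bromide.

Step 4
Reactants: 6 (R)-propylene oxide
Product: 7 (R)-hex-5-en-2-ol
Conditions: allylMgBr, CuI (5 mol%), THF/Et2O, −30 → 0 °C; aqueous work-up
Reagents that add atoms: allylmagnesium bromide, C=CC[Mg]Br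
Why: Copper-catalysed Grignard opening of the epoxide at its CH2 carbon, which leaves the stereocentre of the (R)-epoxide untouched.

Step 5
Reactants: 7 (R)-hex-5-en-2-ol
Product: 8 (R)-tert-butyl(hex-5-en-2-yloxy)dimethylsilane
Conditions: TBSCl, imidazole, DMF, rt
Reagents that add atoms: tert-butyldimethylsilyl chloride, CC(C)(C)[Si](C)(C)Cl
Why: Standard silylation of a secondary alcohol; the silyl ether is non-coordinating and stable to the organolithiums of step 8.

Step 6
Reactants: 8 (R)-tert-butyl(hex-5-en-2-yloxy)dimethylsilane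
Product: 9 (5R)-5-[(tert-butyldimethylsilyl)oxy]hexan-1-ol
Conditions: 9-BBN, THF, 0 °C → rt; then NaOH, H2O2, 0 °C → rt
Reagents that add atoms: hydrogen peroxide, OO
Why: Anti-Markovnikov hydroboration–oxidation of the terminal alkene gives the primary alcohol.

Step 7
Reactants: 9 (5R)-5-[(tert-butyldimethylsilyl)oxy]hexan-1-ol
Product: 10 (5R)-5-[(tert-butyldimethylsilyl)oxy]hexyl N,N-diisopropylcarbamate
Conditions: iPr2NCOCl, Et3N, CH2Cl2, reflux
Reagents that add atoms: N,N-diisopropylcarbamoyl chloride, CC(C)N(C(C)C)C(Cl)=O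
Why: O-Carbamoylation (nucleophilic acyl substitution) installs the hindered carbamate that directs α-lithiation and whose carbonyl carbon becomes C1 of the lactone.

Step 8
Reactants: 10 (5R)-5-[(tert-butyldimethylsilyl)oxy]hexyl N,N-diisopropylcarbamate; 5 1,4-bis(benzyloxy)-2-bromo-3-(bromomethyl)benzene
Product: 14 (3R)-5,8-bis(benzyloxy)-3-[(4R)-4-hydroxypentyl]-3,4-dihydro-1H-isochromen-1-one, via lithiated carbamate 11 (not isolated), via benzylated carbamate 12 (not isolated), via hydroxy amide 13 (not isolated)
Conditions: s-BuLi, (−)-sparteine, Et2O, −78 °C; 5 (toluene), −78 °C; t-BuLi (2.2 equiv), −78 → 0 °C; MeOH; then p-TsOH·H2O (excess), MeOH, 65 °C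
Reagents that add atoms: none
Why: Proposed new method: s-BuLi/(−)-sparteine should remove the pro-S proton next to the carbamate oxygen of 10 (sparteine-mediated asymmetric deprotonation of an O-alkyl carbamate) to give the chelated, configurationally stable (S)-organolithium 11, which is expected to displace the benzylic bromide of 5 with retention and so make the C4–C3 bond and the 3R centre under reagent control (12). t-BuLi then exchanges the aryl bromide only, and the C8a aryllithium adds to the carbamate carbonyl (6-exo-trig, Parham-type cyclization) to make the C1–C8a bond; the tetrahedral intermediate is expected to expel the C3 alkoxide, a 1,5 O→C carbamoyl shift related to the anionic Fries rearrangement, leaving amide 13. In the acidic methanol stage the δ-hydroxyl re-attacks the twisted 2,6-disubstituted amide carbonyl (6-exo-trig), diisopropylamine leaves as its ammonium salt so that the δ-lactone closes with C3 untouched, and the TBS ether is solvolysed. The closest known reaction types are the electrophilic substitution of sparteine-complexed lithiated O-alkyl carbamates, the Parham cyclization of aryllithiums onto carbamates, and the acid lactonization of hydroxy amides from lateral lithiation of o-toluamides; new is their combination into one [3+3] annulation in which the carbamate carbon ends up as the lactone carbonyl. The step needs 11 to attack CH2Br faster than it exchanges with the aryl bromide (SN2 at a benzylic bromide against exchange with a chelated, hindered α-oxy organolithium at −78 °C), and needs Br/Li exchange to outrun attack of t-BuLi on the benzyl ethers or the hindered carbamate, which the low temperature should secure. The remote (R)-silyloxy centre and the benzyl ethers are not involved.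

Step 9
Reactants: 14 (3R)-5,8-bis(benzyloxy)-3-[(4R)-4-hydroxypentyl]-3,4-dihydro-1H-isochromen-1-one
Product: 15 (2R)-5-[(3R)-5,8-bis(benzyloxy)-1-oxo-3,4-dihydro-1H-isochromen-3-yl]pentan-2-yl methanesulfonate
Conditions: MsCl, Et3N, CH2Cl2, 0 °C
Reagents that add atoms: methanesulfonyl chloride, CS(Cl)(=O)=O
Why: Sulfonylation of the only free hydroxyl occurs at oxygen, so the carbinol configuration is retained.

Step 10
Reactants: 16 (R)-mevalonolactone
Product: 17 caesium (R)-mevalonate (caesium (3R)-3,5-dihydroxy-3-methylpentanoate)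
Conditions: CsOH·H2O (1.0 equiv), H2O/MeOH, rt; evaporate, dry under vacuum
Reagents that add atoms: caesium hydroxide monohydrate, [Cs+].[OH-].O
Why: Saponification of the δ-lactone with one equivalent of hydroxide gives the open-chain carboxylate; the tertiary centre is not involved.

Step 11
Reactants: 15 (2R)-5-[(3R)-5,8-bis(benzyloxy)-1-oxo-3,4-dihydro-1H-isochromen-3-yl]pentan-2-yl methanesulfonate; 17 caesium (R)-mevalonate
Product: 18 (2S)-5-[(3R)-5,8-bis(benzyloxy)-1-oxo-3,4-dihydro-1H-isochromen-3-yl]pentan-2-yl (3R)-3,5-dihydroxy-3-methylpentanoate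
Conditions: 17 (2.5 equiv), DMF, 50 °C, Ar
Reagents that add atoms: none
Why: SN2 alkylation of a caesium carboxylate by a secondary mesylate proceeds with inversion and turns the (R)-mesylate into the (S)-ester; the carboxylate is far more nucleophilic than the neutral primary and tertiary hydroxyls, so the mevalonate needs no protection.

Step 12
Reactants: 18 (2S)-5-[(3R)-5,8-bis(benzyloxy)-1-oxo-3,4-dihydro-1H-isochromen-3-yl]pentan-2-yl (3R)-3,5-dihydroxy-3-methylpentanoate
Product: 19 aspergimarin C, (2S)-5-[(3R)-5,8-dihydroxy-1-oxo-3,4-dihydro-1H-isochromen-3-yl]pentan-2-yl (3R)-3,5-dihydroxy-3-methylpentanoate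
Conditions: H2 (1 atm), 10% Pd/C, EtOAc, rt; filtration under Ar
Reagents that add atoms: none
Why: Hydrogenolysis of the two aryl benzyl ethers under neutral conditions should leave the lactone, the δ-hydroxy ester and the tertiary alcohol alone.

**Compound list**

1 | 2-bromobenzene-1,4-diol | Oc1ccc(O)c(Br)c1 | starting material
2 | 1,4-bis(benzyloxy)-2-bromobenzene | Brc1cc(OCc2ccccc2)ccc1OCc1ccccc1 | intermediate
3 | 3,6-bis(benzyloxy)-2-bromobenzaldehyde | O=Cc1c(Br)c(OCc2ccccc2)ccc1OCc1ccccc1 | intermediate (not isolated)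
4 | [3,6-bis(benzyloxy)-2-bromophenyl]methanol | OCc1c(Br)c(OCc2ccccc2)ccc1OCc1ccccc1 | intermediate
5 | 1,4-bis(benzyloxy)-2-bromo-3-(bromomethyl)benzene | BrCc1c(Br)c(OCc2ccccc2)ccc1OCc1ccccc1 | intermediate
6 | (R)-propylene oxide | C[C@@H]1CO1 | starting material
7 | (R)-hex-5-en-2-ol | C[C@@H](O)CCC=C | intermediate
8 | (R)-tert-butyl(hex-5-en-2-yloxy)dimethylsilane | C[C@@H](O[Si](C)(C)C(C)(C)C)CCC=C | intermediate
9 | (5R)-5-[(tert-butyldimethylsilyl)oxy]hexan-1-ol | C[C@@H](O[Si](C)(C)C(C)(C)C)CCCCO | intermediate
10 | (5R)-5-[(tert-butyldimethylsilyl)oxy]hexyl N,N-diisopropylcarbamate | C[C@@H](O[Si](C)(C)C(C)(C)C)CCCCOC(=O)N(C(C)C)C(C)C | intermediate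
11 | (1S,5R)-5-[(tert-butyldimethylsilyl)oxy]-1-lithiohexyl N,N-diisopropylcarbamate (sparteine complex) | [Li][C@@H](CCC[C@@H](C)O[Si](C)(C)C(C)(C)C)OC(=O)N(C(C)C)C(C)C | intermediate (not isolated)
12 | (2R,6R)-1-[3,6-bis(benzyloxy)-2-bromophenyl]-6-[(tert-butyldimethylsilyl)oxy]heptan-2-yl N,N-diisopropylcarbamate | Brc1c(C[C@@H](CCC[C@@H](C)O[Si](C)(C)C(C)(C)C)OC(=O)N(C(C)C)C(C)C)c(OCc2ccccc2)ccc1OCc1ccccc1 | intermediate (not isolated)
13 | 3,6-bis(benzyloxy)-2-[(2R,6R)-6-[(tert-butyldimethylsilyl)oxy]-2-hydroxyheptyl]-N,N-diisopropylbenzamide (lithium alkoxide in the flask) | CC(C)N(C(C)C)C(=O)c1c(C[C@H](O)CCC[C@@H](C)O[Si](C)(C)C(C)(C)C)c(OCc2ccccc2)ccc1OCc1ccccc1 | intermediate (not isolated)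
14 | (3R)-5,8-bis(benzyloxy)-3-[(4R)-4-hydroxypentyl]-3,4-dihydro-1H-isochromen-1-one | C[C@@H](O)CCC[C@@H]1Cc2c(OCc3ccccc3)ccc(OCc3ccccc3)c2C(=O)O1 | intermediate
15 | (2R)-5-[(3R)-5,8-bis(benzyloxy)-1-oxo-3,4-dihydro-1H-isochromen-3-yl]pentan-2-yl methanesulfonate | C[C@@H](OS(C)(=O)=O)CCC[C@@H]1Cc2c(OCc3ccccc3)ccc(OCc3ccccc3)c2C(=O)O1 | intermediate
16 | (R)-mevalonolactone | C[C@@]1(O)CCOC(=O)C1 | starting material
17 | caesium (3R)-3,5-dihydroxy-3-methylpentanoate | [Cs+].[O-]C(=O)C[C@](C)(O)CCO | intermediate
18 | (2S)-5-[(3R)-5,8-bis(benzyloxy)-1-oxo-3,4-dihydro-1H-isochromen-3-yl]pentan-2-yl (3R)-3,5-dihydroxy-3-methylpentanoate | C[C@@H](CCC[C@@H]1Cc2c(OCc3ccccc3)ccc(OCc3ccccc3)c2C(=O)O1)OC(=O)C[C@](C)(O)CCO | intermediate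
19 | aspergimarin C | C[C@@H](CCC[C@@H]1Cc2c(O)ccc(O)c2C(=O)O1)OC(=O)C[C@](C)(O)CCO | target

**Step count and risks**

Total steps: 12. Longest linear sequence: 8 steps (steps 4, 5, 6, 7, 8, 9, 11, 12, from (R)-propylene oxide).

Steps most likely to fail:

Step 8. Electron transfer or bromine–lithium exchange between the lithiated carbamate and the dibromide may compete with SN2 benzylation, which would cost yield and configurational purity at C3. Proton transfer from a benzylic ether CH2 to the aryllithium may also occur before the acyl transfer. The fallback uses known chemistry, sets out from 5 and 10 and returns at 14. Bromide 5 would be borylated at the benzylic position only (B2pin2, CuI, PPh3, LiOMe, DMF, rt) to the benzylic pinacol boronate F1. Lithiation–borylation of 10 (s-BuLi, (−)-sparteine, Et2O, −78 °C; F1; MgBr2·OEt2, reflux; then NaOH, H2O2) should give the (R)-configured homobenzylic alcohol F2: borylation with retention and 1,2-migration with inversion place the benzylic carbon where the lithium stood. Palladium-catalysed carbonylative lactonization of the bromo alcohol (CO 1 atm, Pd(OAc)2, Xantphos, Et3N, toluene, 90 °C) would close the lactone to the silyl ether F3, and HF·pyridine in THF would free 14.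

Step 11. E2 elimination of the secondary mesylate and carboxylate-promoted relactonization of the δ-hydroxy ester (loss of the acyl group as mevalonolactone) may erode the coupling. The fallback sets out from 14 and 17 and returns at 18. Salt 17 would be silylated (TBSCl, imidazole, DMF; then K2CO3, MeOH/H2O to cleave the silyl ester; work-up at pH 5) to (3R)-5-[(tert-butyldimethylsilyl)oxy]-3-hydroxy-3-methylpentanoic acid F4. Mitsunobu esterification of alcohol 14 with F4 (PPh3, DIAD, toluene, 0 °C → rt) should give, with inversion, the silyl-protected ester F5. HF·pyridine in THF/pyridine at 0 °C would then give 18.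

Step 2. Loss of lithium bromide from the ortho-bromoaryllithium (aryne formation) or migration of the halogen may occur before the formamide is captured. The fallback sets out from 2 and returns at 3, which is then reduced as in the second stage of step 2. Bromine–lithium exchange on 2 (n-BuLi, THF, −78 °C) and DMF would give 2,5-bis(benzyloxy)benzaldehyde F6. Its formyl group would be masked in the flask as the α-amino alkoxide (lithium N,N,N′-trimethylethylenediamide, THF, −20 °C). Directed ortho-lithiation (n-BuLi, −20 °C) at the position flanked by the masked aldehyde and OBn, followed by 1,2-dibromotetrachloroethane, would then give 3; the bromine is thus introduced after the formyl carbon instead of before it.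

**Further compounds**

F1 | step 8 | 2-{[3,6-bis(benzyloxy)-2-bromophenyl]methyl}-4,4,5,5-tetramethyl-1,3,2-dioxaborolane | CC1(C)OB(Cc2c(Br)c(OCc3ccccc3)ccc2OCc2ccccc2)OC1(C)C
F2 | step 8 | (2R,6R)-1-[3,6-bis(benzyloxy)-2-bromophenyl]-6-[(tert-butyldimethylsilyl)oxy]heptan-2-ol | Brc1c(C[C@H](O)CCC[C@@H](C)O[Si](C)(C)C(C)(C)C)c(OCc2ccccc2)ccc1OCc1ccccc1
F3 | step 8 | (3R)-5,8-bis(benzyloxy)-3-{(4R)-4-[(tert-butyldimethylsilyl)oxy]pentyl}-3,4-dihydro-1H-isochromen-1-one | C[C@@H](O[Si](C)(C)C(C)(C)C)CCC[C@@H]1Cc2c(OCc3ccccc3)ccc(OCc3ccccc3)c2C(=O)O1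
F4 | step 11 | (3R)-5-[(tert-butyldimethylsilyl)oxy]-3-hydroxy-3-methylpentanoic acid | OC(=O)C[C@](C)(O)CCO[Si](C)(C)C(C)(C)C
F5 | step 11 | (2S)-5-[(3R)-5,8-bis(benzyloxy)-1-oxo-3,4-dihydro-1H-isochromen-3-yl]pentan-2-yl (3R)-5-[(tert-butyldimethylsilyl)oxy]-3-hydroxy-3-methylpentanoate | C[C@@H](CCC[C@@H]1Cc2c(OCc3ccccc3)ccc(OCc3ccccc3)c2C(=O)O1)OC(=O)C[C@](C)(O)CCO[Si](C)(C)C(C)(C)C
F6 | step 2 | 2,5-bis(benzyloxy)benzaldehyde | O=Cc1cc(OCc2ccccc2)ccc1OCc1ccccc1
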